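**Retrosynthetic overview**
1. Target ⇐ removal of two silyl groups; the 4-hydroxybenzoate is built on the C6 alcohol from an aryl iodide and CO; the isovalerate is already in place.
2. C6 alcohol ⇐ C6 ketone of a cis-fused hydroazulenone ⇐ key 1,2-shift of C1 from C6 to C5 in a trans-decalin cis-diol activated at O5 (ring A contracts from six to five, ring B expands from six to seven).
3. Decalin diol ⇐ syn-dihydroxylation of C5=C6, C10 reduction and acylation, and isopropyl 1,2-addition at C4, all on a Wieland–Miescher-type dienedione.
4. Dienedione ⇐ dehydrogenation of the enedione made by a D-proline Robinson annulation (sets C1) of 2,5-dimethylcyclohexane-1,3-dione with methyl vinyl ketone.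
5. Dione ⇐ methyl acetoacetate + methyl crotonate, then C-methylation. Ring order: B (six), A (six), then A→five and B→seven in the shift.

Assumption: atoms keep daucane numbers throughout (C1 methyl-bearing fusion carbon, C4 isopropyl carbinol, C5 fusion CH, C6 aroyloxy carbon, C8=C9, C10 isovaleryloxy carbon), β is the face of the C1 methyl, and tert-butyl(4-iodophenoxy)dimethylsilane is bought.

**Route**

Step 1
Reactants: 1 methyl acetoacetate; 2 methyl (E)-crotonate
Product: 4 5-methylcyclohexane-1,3-dione, via keto ester 3 (not isolated)
Conditions: NaOMe, MeOH, 65 °C; then 6 M HCl, 100 °C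
Reagents that add atoms: none
Why: Michael addition of the acetoacetate enolate to the crotonate and Claisen (Dieckmann-type) closure give the cyclic beta-keto ester 3, whose acid hydrolysis and decarboxylation leave the achiral dione that becomes ring B (classical dihydroresorcinol synthesis).

Step 2
Reactants: 4 5-methylcyclohexane-1,3-dione
Product: 5 2,5-dimethylcyclohexane-1,3-dione
Conditions: MeI, KOH, H2O/MeOH, 65 °C
Reagents that add atoms: iodomethane CI
Why: C-alkylation of the stabilised 1,3-dione enolate at C2 is the standard entry to 2-methyl-1,3-diones and puts in the future angular methyl; the product is achiral because its cis and trans forms interconvert by enolisation.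

Step 3
Reactants: 5 2,5-dimethylcyclohexane-1,3-dione; 6 but-3-en-2-one
Product: 8 (8aR)-3,8a-dimethyl-3,4,8,8a-tetrahydronaphthalene-1,6(2H,7H)-dione (both C3 epimers), via triketone 7 (not isolated)
Conditions: D-proline (35 mol %), DMSO, 35 °C
Reagents that add atoms: none
Why: Michael addition to the vinyl ketone and then the proline-enamine intramolecular aldol condensation (Hajos–Parrish–Eder–Sauer–Wiechert Robinson annulation) close ring A on one of the two enantiotopic ring carbonyls, so that D-proline sets the quaternary carbon C1 as R; both C8 methyl epimers are carried on because C8 becomes trigonal in step 4, and the enantiomeric excess can be raised by crystallising diol 12.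

Step 4
Reactants: 8 enedione (both C8 epimers)
Product: 9 (8aR)-3,8a-dimethyl-4,7,8,8a-tetrahydronaphthalene-1,6-dione
Conditions: Pd(OCOCF3)2 (5 mol %), DMSO (10 mol %), O2 (1 atm), AcOH, 80 °C
Reagents that add atoms: none
Why: Aerobic palladium-catalysed alpha,beta-dehydrogenation of the saturated ring B ketone, which can form an enolate only towards C9, gives the C8=C9 beta-methyl enone and merges the C8 epimers, while the already conjugated ring A enone reacts far more slowly.

Step 5
Reactants: 9 dienedione
Product: 11 C4 triethylsilyl ether of the isopropyl adduct (4β-OSiEt3 and 4α-isopropyl), via magnesium alkoxide 10 (not isolated)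
Conditions: iPrMgCl, LaCl3·2LiCl, THF, −40 °C; then Et3SiOTf, −40 to 0 °C
Reagents that add atoms: isopropylmagnesium chloride CC(C)[Mg]Cl; triethylsilyl trifluoromethanesulfonate CC[Si](CC)(CC)OS(=O)(=O)C(F)(F)F
Why: The lanthanum-activated Grignard 1,2-addition takes place at the less hindered ring A enone carbonyl (the ring B carbonyl is flanked by the quaternary C1) and, as with steroidal 4-en-3-ones, from the face opposite the angular methyl, so C4 receives the isopropyl group on the alpha face and the oxygen on the beta face, and the tertiary alkoxide is silylated in the same flask.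

Step 6
Reactants: 11 silyl ether
Product: 12 trans-decalin 5α,6α-diol
Conditions: OsO4 (10 mol %), NMO, citric acid, t-BuOH/H2O, 40 °C
Reagents that add atoms: N-methylmorpholine N-oxide C[N+]1([O-])CCOCC1; water O
Why: Catalytic osmium tetroxide syn-dihydroxylation (Upjohn conditions) attacks the only electron-rich alkene from the alpha face, opposite both the angular methyl and the allylic silyloxy group (Kishi-type anti selectivity, as for 5-ene steroids), which gives the trans-fused cis-diol with the secondary C5 hydroxyl equatorial and anti to the C1 methyl; the enone alkene is too electron-poor to compete.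

Step 7
Reactants: 12 diol enone
Product: 13 5α,6α,10β-triol
Conditions: NaBH4, CeCl3·7H2O, MeOH, −78 °C
Reagents that add atoms: none
Why: Luche 1,2-reduction delivers hydride to the C10 enone carbonyl axially from the face opposite the adjacent angular methyl, as in Wieland–Miescher ketone reductions, which sets the C10 hydroxyl beta (cis to the C1 methyl).

Step 8
Reactants: 13 triol
Product: 14 C10 isovalerate of the 5α,6α-diol
Conditions: isovaleryl chloride, pyridine, DMAP (cat.), CH2Cl2, −20 °C
Reagents that add atoms: 3-methylbutanoyl chloride CC(C)CC(Cl)=O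
Why: DMAP-catalysed acylation is site-selective for the allylic C10 hydroxyl because the C5 hydroxyl lies between two fully substituted carbons and the C6 hydroxyl is tertiary, so the isovalerate of the target is installed and no stereocentre is touched.

Step 9 (key step)
Reactants: 14 diol isovalerate
Product: 16 cis-fused hydroazulen-6-one (5β-H), via phosphinite 15 (not isolated)
Conditions: Ph2PCl, Et3N, DMAP (cat.), THF, −20 °C; then 2,6-dimethyl-1,4-benzoquinone, CH2Cl2, 0 to 25 °C
Reagents that add atoms: none
Why: Proposed new method: the only accessible secondary hydroxyl (C5) is turned into its diphenylphosphinite and then, with 2,6-dimethyl-1,4-benzoquinone, into an alkoxyphosphonium aryloxide betaine (the activation mode of the Mukaiyama oxidation–reduction condensation), whose equatorial C5–O bond is antiperiplanar to the C6–C1 ring bond, so C1 migrates from C6 to C5 with inversion at C5 and retention at C1 while the C6 hydroxyl becomes the ketone and gives its proton to the aryloxide, contracting ring A to five and expanding ring B to seven carbons and setting the cis ring fusion (5-beta-H) under neutral conditions that spare the epimerisable C5 centre, the allylic ester and the C4 silyl ether (which cannot drive the competing C3 shift); the closest known reactions are the pinacol-type (semipinacol) shift of cis-diol monosulfonates used for decalin-to-hydroazulene conversions and the redox-condensation substitution of hindered alcohols with inversion.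

Step 10
Reactants: 16 hydroazulenone
Product: 17 6α-alcohol
Conditions: NaBH4, CeCl3·7H2O, MeOH, −78 °C
Reagents that add atoms: none
Why: Borohydride reduction under Luche conditions adds hydride to the cycloheptanone carbonyl from the convex beta face that carries H5 (Felkin–Anh, anti to the bulky C4 substituent on the concave face), which gives the 6-alpha alcohol without touching the ester or the alkene.

Step 11
Reactants: 17 6α-alcohol; 18 tert-butyl(4-iodophenoxy)dimethylsilane
Product: 20 bis-silyl diester, via aroyl chloride 19 (not isolated)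
Conditions: 18, CO (4 atm), Pd(P(t-Bu)3)2 (5 mol %), Bu4NCl, toluene, 110 °C; then 17, DMAP, i-Pr2NEt, 50 °C
Reagents that add atoms: carbon monoxide [C-]#[O+]
Why: Palladium-catalysed chlorocarbonylation of the aryl iodide generates the aroyl chloride in the flask (carbonylative acid chloride synthesis), and DMAP-catalysed acyl transfer then esterifies the hindered C6 hydroxyl with retention, the tertiary C4 oxygen being masked as its silyl ether.

Step 12
Reactants: 20 bis-silyl diester
Product: 21 target
Conditions: Et3N·3HF, MeCN, 50 °C
Reagents that add atoms: none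
Why: Fluoride-mediated desilylation removes the phenolic tert-butyldimethylsilyl and the tertiary triethylsilyl groups, while the two carboxylic esters, the alkene and all five stereocentres are unaffected, and so gives the target.

**Compound list**
1 | methyl 3-oxobutanoate (methyl acetoacetate) | CC(=O)CC(=O)OC | starting material
2 | methyl (E)-but-2-enoate (methyl crotonate) | C/C=C/C(=O)OC | starting material
3 | methyl 2-methyl-4,6-dioxocyclohexane-1-carboxylate (as sodium enolate in the flask) | COC(=O)C1C(C)CC(=O)CC1=O | intermediate
4 | 5-methylcyclohexane-1,3-dione | CC1CC(=O)CC(=O)C1 | intermediate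
5 | 2,5-dimethylcyclohexane-1,3-dione | CC1CC(=O)C(C)C(=O)C1 | intermediate
6 | but-3-en-2-one (methyl vinyl ketone) | C=CC(C)=O | starting material
7 | 2,5-dimethyl-2-(3-oxobutyl)cyclohexane-1,3-dione | CC(=O)CCC1(C)C(=O)CC(C)CC1=O | intermediate
8 | (8aR)-3,8a-dimethyl-3,4,8,8a-tetrahydronaphthalene-1,6(2H,7H)-dione, both C3 (daucane C8) epimers | CC1CC(=O)[C@]2(C)CCC(=O)C=C2C1 | intermediate
9 | (8aR)-3,8a-dimethyl-4,7,8,8a-tetrahydronaphthalene-1,6-dione | CC1=CC(=O)[C@]2(C)CCC(=O)C=C2C1 | intermediate
10 | chloromagnesium alkoxide of the C4 isopropyl adduct of 9 (O on the β face, isopropyl α) | CC1=CC(=O)[C@]2(C)CC[C@](O[Mg]Cl)(C(C)C)C=C2C1 | intermediate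
11 | (8aR)-6-isopropyl-3,8a-dimethyl-6-(triethylsilyloxy)-6,7,8,8a-tetrahydronaphthalen-1(4H)-one; silyloxy cis to the 8a-methyl | CC1=CC(=O)[C@]2(C)CC[C@](O[Si](CC)(CC)CC)(C(C)C)C=C2C1 | intermediate
12 | 4a,5-dihydroxy-6-isopropyl-3,8a-dimethyl-6-(triethylsilyloxy)-4a,5,6,7,8,8a-hexahydronaphthalen-1(4H)-one; trans-decalin, both hydroxyls trans to the 8a-methyl (daucane 5α,6α), silyloxy cis to it | CC1=CC(=O)[C@]2(C)CC[C@](O[Si](CC)(CC)CC)(C(C)C)[C@H](O)[C@@]2(O)C1 | intermediate
13 | 6-isopropyl-3,8a-dimethyl-6-(triethylsilyloxy)-1,4,4a,5,6,7,8,8a-octahydronaphthalene-1,4a,5-triol; 1-OH (daucane C10) cis to the 8a-methyl, 4a- and 5-OH trans to it | CC1=C[C@@H](O)[C@]2(C)CC[C@](O[Si](CC)(CC)CC)(C(C)C)[C@H](O)[C@@]2(O)C1 | intermediate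
14 | 1-(3-methylbutanoate) of triol 13 (ester at daucane C10; C5 and C6 hydroxyls free) | CC1=C[C@@H](OC(=O)CC(C)C)[C@]2(C)CC[C@](O[Si](CC)(CC)CC)(C(C)C)[C@H](O)[C@@]2(O)C1 | intermediate
15 | C5 O-diphenylphosphinite of 14 | CC1=C[C@@H](OC(=O)CC(C)C)[C@]2(C)CC[C@](O[Si](CC)(CC)CC)(C(C)C)[C@H](OP(c3ccccc3)c3ccccc3)[C@@]2(O)C1 | intermediate
16 | 3-isopropyl-6,8a-dimethyl-4-oxo-3-(triethylsilyloxy)-1,2,3,3a,4,5,8,8a-octahydroazulen-8-yl 3-methylbutanoate; cis-fused, 1β-Me, 5β-H, 4β-OSiEt3, 10β-acyloxy (daucane numbering) | CC1=C[C@@H](OC(=O)CC(C)C)[C@]2(C)CC[C@](O[Si](CC)(CC)CC)(C(C)C)[C@@H]2C(=O)C1 | intermediate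
17 | 4-hydroxy-3-isopropyl-6,8a-dimethyl-3-(triethylsilyloxy)-1,2,3,3a,4,5,8,8a-octahydroazulen-8-yl 3-methylbutanoate; 6α-OH (daucane numbering) | CC1=C[C@@H](OC(=O)CC(C)C)[C@]2(C)CC[C@](O[Si](CC)(CC)CC)(C(C)C)[C@@H]2[C@H](O)C1 | intermediate
18 | tert-butyl(4-iodophenoxy)dimethylsilane | CC(C)(C)[Si](C)(C)Oc1ccc(I)cc1 | starting material
19 | 4-(tert-butyldimethylsilyloxy)benzoyl chloride | CC(C)(C)[Si](C)(C)Oc1ccc(cc1)C(Cl)=O | intermediate
20 | 3-isopropyl-6,8a-dimethyl-8-(3-methylbutanoyloxy)-3-(triethylsilyloxy)-1,2,3,3a,4,5,8,8a-octahydroazulen-4-yl 4-(tert-butyldimethylsilyloxy)benzoate; configuration as in 21 | CC1=C[C@@H](OC(=O)CC(C)C)[C@]2(C)CC[C@](O[Si](CC)(CC)CC)(C(C)C)[C@@H]2[C@H](OC(=O)c3ccc(O[Si](C)(C)C(C)(C)C)cc3)C1 | intermediate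
21 | [(3S,3aS,4R,8R,8aR)-3-hydroxy-6,8a-dimethyl-8-(3-methylbutanoyloxy)-3-(propan-2-yl)-1,2,3,3a,4,5,8,8a-octahydroazulen-4-yl] 4-hydroxybenzoate (CNP0086724.1) | CC1=C[C@@H](OC(=O)CC(C)C)[C@]2(C)CC[C@](O)(C(C)C)[C@@H]2[C@H](OC(=O)c2ccc(O)cc2)C1 | target

**Step count and risks**

Total steps: 12. Longest linear sequence: 12 steps (1 and 2 to 21); the aryl iodide 18 enters in step 11.

The three steps most likely to fail:

Step 9, the new activation for the key shift. The phosphinite may form slowly at the crowded C5 hydroxyl, or the betaine may collapse without the shift. The fallback uses known chemistry and sets out from 14. Mesylation with MsCl and Et3N in CH2Cl2 at −20 °C gives the hydroxy mesylate F1. Treatment with Et3Al in CH2Cl2 at −78 °C then triggers the organoaluminium-promoted pinacol-type shift of this hydroxy mesylate and returns to the route at 16.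

Step 11, esterification of a very hindered secondary alcohol by an aroyl chloride made in the flask. The fallback sets out from 18 and 17. Iodine–lithium exchange on 18 with n-BuLi in THF at −78 °C and quenching with CO2 gives 4-(tert-butyldimethylsilyloxy)benzoic acid F2. Yamaguchi esterification of 17 with this acid (2,4,6-trichlorobenzoyl chloride, Et3N, DMAP, toluene) returns to the route at 20.

Step 10, facial selectivity of hydride addition to a flexible seven-membered ketone. The fallback sets out from 16. If the 6β-alcohol F3 is the main product it is kept. Mitsunobu esterification (PPh3, diisopropyl azodicarboxylate, THF) with the acid F2 inverts C6 and installs the aroyl group in one operation, returning to the route at 20.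

Further compounds
F1 | step 9 | C5 methanesulfonate of 14 (C6 hydroxyl free) | CC1=C[C@@H](OC(=O)CC(C)C)[C@]2(C)CC[C@](O[Si](CC)(CC)CC)(C(C)C)[C@H](OS(C)(=O)=O)[C@@]2(O)C1
F2 | step 11 | 4-(tert-butyldimethylsilyloxy)benzoic acid | CC(C)(C)[Si](C)(C)Oc1ccc(cc1)C(=O)O
F3 | step 10 | 6β-alcohol (C6 epimer of 17) | CC1=C[C@@H](OC(=O)CC(C)C)[C@]2(C)CC[C@](O[Si](CC)(CC)CC)(C(C)C)[C@@H]2[C@@H](O)C1
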